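One mole of X turned into J should cost one mole of G, and that is the zero of my scale: at that cost, a flask that has made J and a fresh flask with the same X and G go at the same rate.

| setting | gamma | zeta | theta | beta | eta |
|---|---|---|---|---|---|
| X | 0.500 M | 0.250 M | 0.500 M | 0.250 M | 0.500 M |
| G | 1.25 M | 1.00 M | 2.50 M | 1.25 M | 1.25 M |
| time |  |  |  |  | 240 s |

| gamma run: time / s | gamma run: [X] / M | zeta run: time / s | zeta run: [X] / M | theta run: time / s | theta run: [X] / M | beta run: time / s | beta run: [X] / M |
|---|---|---|---|---|---|---|---|
| 2.4 | 0.4822 | 2.4 | 0.2438 | 2.4 | 0.4385 | 2.4 | 0.2408 |
| 4.6 | 0.4670 | 4.6 | 0.2414 | 4.6 | 0.3932 | 4.6 | 0.2370 |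
| 8.8 | 0.4446 | 8.8 | 0.2335 | 8.8 | 0.3258 | 8.8 | 0.2211 |
| 17 | 0.4093 | 17 | 0.2186 | 17 | 0.2399 | 17 | 0.1965 |
| 32 | 0.3549 | 32 | 0.1930 | 32 | 0.1448 | 32 | 0.1699 |
| 61 | 0.2861 | 61 | 0.1581 | 61 | 0.0694 | 61 | 0.1290 |

(standard deviation of a reading: 0.002 M)

* the exponent of [G] in the starting rate at the charge of the gamma run (at the point where two percent of the X have become J)
* the exponent of [X] in the starting rate at the charge of the gamma run (at the point where two percent of the X have become J) (one fixed amount of J, the same in the runs compared)
* the zeta run starts with 0.250 M less of X and of G than the gamma run, and with no J. Compared where both hold the same amount of X, once fifteen percent of what the zeta run was charged with has turned into J, is the zeta run faster, slower or alike (within a tenth)?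
* X in the eta run at 240 s, as a share of the X charged
* which of these the readings show (the second partner pairs with itself / the two partners rest in a complex / the product binds the second partner / two substrates go astray together)

- Overall: X + G -> J.
- Constant volume, constant temperature.
- A reading of a species includes what of it is bound.
- "The second partner" is G.
- An order is taken over about fifteen percent of the charge, up and down.

First the orders, from the earliest drops. Theta against gamma, with doubled G, reads 1.79, and gamma against beta, with doubled X, reads 0.939. I take rate = k·X·G², order two in G and one in X.

The gamma run's first stretch gives k = 0.00892 M⁻² s⁻¹. Between its last two readings the rate is 2.37 mM s⁻¹ at 0.321 M of X. That rate implies a G whose loss per J made is 1.89, not one.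

The weak link is k itself, since I read it at one G per X. Reread at two G per X, it becomes 0.00934 M⁻² s⁻¹, and the loss becomes 2.00. This is the toll, the moles of G gone from the working pool per mole of J made. One goes into J by the overall equation, and I read the other as held by J, so the product binds G.

Working G is then the charge minus toll times J. At the asked point, the zeta run has made 0.0375 M of J and gamma 0.287 M, so the zeta run is faster than gamma by a factor of 1.88. Integrating the law for the eta run, which has gamma's charge, X reaches 28.6% of its charge at 239 s, so that is my share at 240 s.

The forecast gives orders 2 and 1, faster, 24% and "the product binds the second partner", saying “J is tying up G”, and its share lies below mine.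

The flask gives orders 2.0 and 1.0, faster, 28.7% and "the product binds the second partner".

    X + 2 G → J + G (0.009060 M⁻² s⁻¹)
    G + J ⇌ GJ, settled at all times (95.30 M⁻¹)

The toll of 2.00 reads as one G that goes into J and one held as GJ for each J. The zeta run shows it: at equal X it goes 1.9 times as fast as gamma, against my 1.88, and the ratio falls to 1.0 without the tying up of G as GJ. Carried to the zeta run's own charge, the toll puts J at half of the X charged at 102 s, and the run reached it at 105 s.

The readings come from a simulation from invented constants; the scatter is artificial.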